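**Retrosynthetic overview**
1. Target 27 ← ester cleavage and cinnamylphosphonate olefination of the C5 aldehyde ← cyclohexene ester 22.
2. 22 ← loss of CO from crystalline cyclohept-3-enone 21. The deleted carbonyl bridges the adjacent quaternary carbons C4 (Me, CO2Me) and C5 (Et, CH2OR, allylic to C6=C7) of the ring C3a–C4–C5–C6=C7–C7a; the plan rests on this pair, each carbon carrying a radical-stabilising group.
3. 21 ← ring-closing metathesis (C6=C7) of diene 20 ← aldol addition and oxidation joining ester 10 (C4 as an ester α-carbon) to aldehyde 17 (C5 as a preformed quaternary carbon).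
4. 10 ← 2-ethyl enone 5 (Mukaiyama–Michael, enol triflate reduction) ← (S)-4-silyloxycyclopentenone 1; 17 ← (E)-2-ethylbut-2-enoic acid 11 by enantioselective deconjugative alkylation.
5. Ring order: cyclopentene (present from 1) → seven-membered ring (RCM) → cyclohexene (ring contraction in the key step).

Key step: step 15

Remark on numbering: indene numbering of the target is used for all intermediates (C1 CHMe, C2=C3, C3a, C4, C5, C6=C7, C7a); the carbonyl carbon that is later lost lies between C4 and C5.
Assumption 1: keto ester 21 is taken to crystallise (the 4-bromobenzoate is carried for that purpose) in a packing that leaves room for C4–C5 closure; a polymorph screen precedes step 15.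
Assumption 2: which antipode of the chiral tetramine base gives (R)-12 is settled in a trial alkylation (both antipodes are accessible); (R,R) is written.
Remark on the C4 ester: once the C5 hydroxymethyl group is free it sits cis to the C4 methyl ester and can close a γ-lactone, so the benzoate is removed reductively (step 16) and not by basic methanolysis.

**Route**

Step 1
Reactants: 1 (S)-4-[(tert-butyldimethylsilyl)oxy]cyclopent-2-en-1-one
Product: 3 (4R,5S)-5-methyl-4-(prop-1-en-2-yl)cyclopent-2-en-1-one, via β-silyloxy ketone 2 (not isolated)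
Conditions: CH2=C(Me)MgBr, CuBr·SMe2 (cat.), THF, −78 °C; MeI, HMPA, −78 → −30 °C; then DBU, CH2Cl2, 0 °C
Reagents that add atoms: isopropenylmagnesium bromide C=C(C)[Mg]Br; iodomethane CI
Why: Copper-mediated conjugate addition places the isopropenyl group anti to the silyloxy group, the enolate is methylated anti to that new group, and DBU then eliminates silanol (E1cB) to give the trans-4,5-disubstituted enone, so the silyloxy centre of 1 sets C7a and C1 of the target before it is erased.

Step 2
Reactants: 3 (4R,5S)-5-methyl-4-(prop-1-en-2-yl)cyclopent-2-en-1-one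
Product: 4 (4S,5S)-2-iodo-5-methyl-4-(prop-1-en-2-yl)cyclopent-2-en-1-one
Conditions: I2, pyridine, CH2Cl2, 0 °C → rt
Reagents that add atoms: iodine II
Why: α-Iodination of the enone by reversible conjugate addition of pyridine, iodination of the enolate and E1cB loss of pyridine (Baylis–Hillman-type pathway) should leave both stereocentres untouched.

Step 3
Reactants: 4 (4S,5S)-2-iodo-5-methyl-4-(prop-1-en-2-yl)cyclopent-2-en-1-one
Product: 5 (4R,5S)-2-ethyl-5-methyl-4-(prop-1-en-2-yl)cyclopent-2-en-1-one
Conditions: Et2Zn, PdCl2(dppf) (5 mol%), THF, 0 °C → rt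
Reagents that add atoms: diethylzinc CC[Zn]CC
Why: Negishi cross-coupling (oxidative addition into the vinyl C–I bond, transmetallation from zinc, reductive elimination) installs the ethyl group of C3 under base-free conditions that spare the γ-stereocentre.

Step 4
Reactants: 6 methyl propanoate
Product: 7 (E)-1-methoxy-1-(trimethylsilyloxy)prop-1-ene
Conditions: LDA, THF, −78 °C; TMSCl, −78 °C → rt; distil
Reagents that add atoms: chlorotrimethylsilane C[Si](C)(C)Cl
Why: Kinetic deprotonation of the ester and O-silylation of the lithium enolate give the silyl ketene acetal, whose geometry has no consequence later.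

Step 5
Reactants: 5 (4R,5S)-2-ethyl-5-methyl-4-(prop-1-en-2-yl)cyclopent-2-en-1-one; 7 (E)-1-methoxy-1-(trimethylsilyloxy)prop-1-ene
Product: 8 methyl (2RS)-2-[(1S,4S,5R)-2-ethyl-4-methyl-5-(prop-1-en-2-yl)-3-(trimethylsilyloxy)cyclopent-2-en-1-yl]propanoate
Conditions: Ph3C+ SbCl6− (5 mol%), CH2Cl2, −78 °C; pyridine quench, non-aqueous work-up
Reagents that add atoms: none
Why: Trityl-cation-catalysed Mukaiyama–Michael addition: the ketene acetal attacks the β-carbon of the enone on the face opposite the neighbouring isopropenyl group, which sets C3a trans to C7a, and silyl transfer gives the C2=C3 enol ether regiospecifically; the propanoate α-centre forms as a mixture and is planarised again in step 12.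

Step 6
Reactants: 8 methyl (2RS)-2-[(1S,4S,5R)-2-ethyl-4-methyl-5-(prop-1-en-2-yl)-3-(trimethylsilyloxy)cyclopent-2-en-1-yl]propanoate
Product: 9 methyl (2RS)-2-[(1S,4S,5R)-2-ethyl-4-methyl-5-(prop-1-en-2-yl)-3-(trifluoromethylsulfonyloxy)cyclopent-2-en-1-yl]propanoate
Conditions: CsF, PhNTf2, DME, rt
Reagents that add atoms: N-phenylbis(trifluoromethanesulfonimide) O=S(=O)(N(c1ccccc1)S(=O)(=O)C(F)(F)F)C(F)(F)F
Why: Fluoride cleaves the Si–O bond and the caesium enolate is O-sulfonylated before it can equilibrate, so the enol triflate keeps the C2=C3 position fixed in step 5, and the methyl ester is not attacked as it would be by an alkyllithium.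

Step 7
Reactants: 9 methyl (2RS)-2-[(1S,4S,5R)-2-ethyl-4-methyl-5-(prop-1-en-2-yl)-3-(trifluoromethylsulfonyloxy)cyclopent-2-en-1-yl]propanoate
Product: 10 methyl (2RS)-2-[(1S,4R,5S)-2-ethyl-4-methyl-5-(prop-1-en-2-yl)cyclopent-2-en-1-yl]propanoate
Conditions: Pd(OAc)2 (5 mol%), dppf, HCO2H, Bu3N, DMF, 60 °C
Reagents that add atoms: none
Why: Palladium-catalysed formate reduction of the enol triflate (oxidative addition, formate exchange, decarboxylation to Pd–H, reductive elimination) replaces OTf by H and leaves the C2=C3 alkene with ethyl on C3, the other alkenes and the ester being inert.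

Step 8
Reactants: 11 (E)-2-ethylbut-2-enoic acid
Product: 12 (R)-2-[(benzyloxy)methyl]-2-ethylbut-3-enoic acid
Conditions: (R,R)-N,N′-bis(1-phenyl-2-piperidinoethyl)propane-1,3-diamine (1.05 equiv), n-BuLi (4 equiv), THF, 0 → −78 °C; BnOCH2Cl, −78 °C; aq. HCl (tetramine recovered)
Reagents that add atoms: benzyl chloromethyl ether ClCOCc1ccccc1
Why: Double deprotonation gives the cross-conjugated dienediolate, which is held in a mixed aggregate with the chiral dilithium amide and is alkylated at the α-carbon on one enantiotopic face (enantioselective deconjugative alkylation of an α-branched unsaturated acid with a chiral lithium amide as traceless auxiliary), which sets the quaternary centre that becomes C5.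

Step 9
Reactants: 12 (R)-2-[(benzyloxy)methyl]-2-ethylbut-3-enoic acid
Product: 13 (R)-2-ethyl-2-(hydroxymethyl)but-3-enoic acid
Conditions: BCl3, CH2Cl2, −78 → −20 °C; aq. NaHCO3, then acidify
Reagents that add atoms: none
Why: Boron trichloride cleaves the benzyl ether by Lewis-acid-assisted displacement at the benzylic carbon at low temperature, where the vinyl group and the quaternary centre are untouched (hydrogenolysis is excluded by the alkene).

Step 10
Reactants: 13 (R)-2-ethyl-2-(hydroxymethyl)but-3-enoic acid; 14 4-bromobenzoyl chloride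
Product: 15 (R)-2-{[(4-bromobenzoyl)oxy]methyl}-2-ethylbut-3-enoic acid
Conditions: pyridine, DMAP (cat.), CH2Cl2, 0 °C → rt; aq. NaHCO3 (cleaves any mixed anhydride), then H3O+; recrystallise
Reagents that add atoms: none
Why: DMAP-catalysed O-acylation of the primary alcohol installs the bromobenzoate that later carries crystallinity, and crystallisation of this acid (if needed as a salt with a chiral amine) should raise the enantiomeric purity and allow the (R) configuration to be checked by anomalous-dispersion X-ray analysis.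

Step 11
Reactants: 15 (R)-2-{[(4-bromobenzoyl)oxy]methyl}-2-ethylbut-3-enoic acid
Product: 17 (R)-2-ethyl-2-formylbut-3-en-1-yl 4-bromobenzoate, via acid chloride 16 (not isolated)
Conditions: (COCl)2, DMF (cat.), CH2Cl2, rt; evaporate; LiAlH(O-t-Bu)3, THF, −78 °C
Reagents that add atoms: none
Why: The acid chloride has no α-hydrogen and is reduced by the bulky, mild hydride only to the aldehyde at −78 °C (acid chloride to aldehyde reduction), the aryl ester being unreactive under these conditions and the quaternary centre unable to epimerise.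

Step 12
Reactants: 10 methyl (2RS)-2-[(1S,4R,5S)-2-ethyl-4-methyl-5-(prop-1-en-2-yl)cyclopent-2-en-1-yl]propanoate; 17 (R)-2-ethyl-2-formylbut-3-en-1-yl 4-bromobenzoate
Product: 19 methyl (2R,3RS,4R)-4-{[(4-bromobenzoyl)oxy]methyl}-4-ethyl-2-[(1R,4R,5S)-2-ethyl-4-methyl-5-(prop-1-en-2-yl)cyclopent-2-en-1-yl]-3-hydroxy-2-methylhex-5-enoate, via silyl ketene acetal 18 (not isolated)
Conditions: LDA, THF, −78 °C; TMSCl; solvent switch to CH2Cl2; 17, BF3·OEt2, −78 °C; aq. NaHCO3
Reagents that add atoms: none
Why: Mukaiyama aldol addition of the fully substituted silyl ketene acetal to the BF3-activated aldehyde through an open transition state: allylic 1,3-strain should hold H-3a in the plane of the ketene acetal, and the electrophile is expected to enter C4 from the face next to H-7a and away from the C3 ethyl group, which gives the (R) quaternary centre C4 (CO2Me cis to H-3a in the later ring); the carbinol forms as a mixture that step 13 removes, and the absence of a metal alkoxide avoids migration of the benzoate.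

Step 13
Reactants: 19 methyl (2R,3RS,4R)-4-{[(4-bromobenzoyl)oxy]methyl}-4-ethyl-2-[(1R,4R,5S)-2-ethyl-4-methyl-5-(prop-1-en-2-yl)cyclopent-2-en-1-yl]-3-hydroxy-2-methylhex-5-enoate
Product: 20 methyl (2R,4R)-4-{[(4-bromobenzoyl)oxy]methyl}-4-ethyl-2-[(1R,4R,5S)-2-ethyl-4-methyl-5-(prop-1-en-2-yl)cyclopent-2-en-1-yl]-2-methyl-3-oxohex-5-enoate
Conditions: Dess–Martin periodinane, NaHCO3, CH2Cl2, rt
Reagents that add atoms: none
Why: Dess–Martin oxidation of the hindered secondary alcohol should give the ketone flanked by the two quaternary carbons under nearly neutral conditions, so neither retro-aldol cleavage nor benzoate migration is expected.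

Step 14
Reactants: 20 methyl (2R,4R)-4-{[(4-bromobenzoyl)oxy]methyl}-4-ethyl-2-[(1R,4R,5S)-2-ethyl-4-methyl-5-(prop-1-en-2-yl)cyclopent-2-en-1-yl]-2-methyl-3-oxohex-5-enoate
Product: 21 methyl (1R,3aR,4R,6R,8aS)-6-{[(4-bromobenzoyl)oxy]methyl}-3,6-diethyl-1,4,8-trimethyl-5-oxo-1,3a,4,5,6,8a-hexahydroazulene-4-carboxylate
Conditions: Hoveyda–Grubbs II (10 mol%), toluene (2 mM), 80 °C, Ar sparge
Reagents that add atoms: none
Why: Ring-closing metathesis: the catalyst should load on the monosubstituted vinyl group of C5 and close onto the 1,1-disubstituted isopropenyl group to give the trisubstituted C6=C7 alkene of the cyclohept-3-enone, the two quaternary carbons favouring the folded conformer; the cyclopentene alkene does not take part and no stereocentre is affected.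

Step 15
Reactants: 21 methyl (1R,3aR,4R,6R,8aS)-6-{[(4-bromobenzoyl)oxy]methyl}-3,6-diethyl-1,4,8-trimethyl-5-oxo-1,3a,4,5,6,8a-hexahydroazulene-4-carboxylate
Product: 22 methyl (1R,3aR,4R,5S,7aS)-5-{[(4-bromobenzoyl)oxy]methyl}-3,5-diethyl-1,4,7-trimethyl-3a,4,5,7a-tetrahydro-1H-indene-4-carboxylate
Conditions: hν (medium-pressure Hg lamp, λ > 300 nm), crystalline 21 as aqueous suspension (CTAB), 5–10 °C
Reagents that add atoms: none
Why: n→π* excitation of the crystalline β,γ-unsaturated ketone causes Norrish type I cleavage of the C(O)–C5 bond to an acyl/allyl radical pair, and the acyl radical loses CO because the C4 radical left behind is tertiary and ester-stabilised. The closest known reaction type is the solid-state photodecarbonylation of crystalline hexasubstituted ketones whose two α-carbons both carry radical-stabilising groups, which couples the two radicals with retention. The cyclohexene ring is closed by radical–radical recombination of the C4/C5 1,6-biradical, formally a ring contraction from seven to six members; coupling at the allyl terminus C7 would need a cyclobutane and is not expected. C4 and C5 should keep the configurations built in steps 12 and 8, because the lattice and the C3a–C7a tether leave no room for rotation about C3a–C4 or C5–C6 before the bond forms. The step needs decarbonylation to outrun re-closure of the acyl radical at C7 (1,3-acyl shift) and needs retention at both radicals; the first is secured by the ester on C4 and the allyl stabilisation at C5, the second by the rigid crystal, and irradiation above 300 nm keeps the bromobenzoate unexcited.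

Step 16
Reactants: 22 methyl (1R,3aR,4R,5S,7aS)-5-{[(4-bromobenzoyl)oxy]methyl}-3,5-diethyl-1,4,7-trimethyl-3a,4,5,7a-tetrahydro-1H-indene-4-carboxylate
Product: 23 methyl (1R,3aR,4R,5S,7aS)-3,5-diethyl-5-(hydroxymethyl)-1,4,7-trimethyl-3a,4,5,7a-tetrahydro-1H-indene-4-carboxylate
Conditions: DIBAL-H (2.5 equiv), CH2Cl2, −78 °C; Rochelle salt; crude used at once
Reagents that add atoms: none
Why: DIBAL-H reduces the accessible aryl ester (reductive ester cleavage) while the C4 methyl ester, shielded by two quaternary carbons, should survive, and the alcohol is set free as an aluminium alkoxide at −78 °C and not as a basic alkoxide that would close the cis γ-lactone onto the C4 ester.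

Step 17
Reactants: 23 methyl (1R,3aR,4R,5S,7aS)-3,5-diethyl-5-(hydroxymethyl)-1,4,7-trimethyl-3a,4,5,7a-tetrahydro-1H-indene-4-carboxylate
Product: 24 methyl (1R,3aR,4R,5S,7aS)-3,5-diethyl-5-formyl-1,4,7-trimethyl-3a,4,5,7a-tetrahydro-1H-indene-4-carboxylate
Conditions: Dess–Martin periodinane, NaHCO3, CH2Cl2, 0 °C
Reagents that add atoms: none
Why: Dess–Martin oxidation of the neopentylic primary alcohol gives the aldehyde, which has no α-hydrogen and so cannot epimerise or enolise.

Step 18
Reactants: 24 methyl (1R,3aR,4R,5S,7aS)-3,5-diethyl-5-formyl-1,4,7-trimethyl-3a,4,5,7a-tetrahydro-1H-indene-4-carboxylate; 25 diethyl [(E)-3-phenylprop-2-en-1-yl]phosphonate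
Product: 26 methyl (1R,3aR,4R,5S,7aS)-3,5-diethyl-1,4,7-trimethyl-5-[(1E,3E)-4-phenylbuta-1,3-dien-1-yl]-3a,4,5,7a-tetrahydro-1H-indene-4-carboxylate
Conditions: 25, n-BuLi, THF, −78 °C; then 24, −78 °C → rt
Reagents that add atoms: none
Why: Horner–Wadsworth–Emmons olefination: the lithiated cinnamylphosphonate adds through its α-carbon to the non-enolisable aldehyde and elimination of phosphate should give the new C1′=C2′ alkene with E geometry (semi-stabilised phosphonate, bulky aldehyde), the E styryl alkene being carried in from 25.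

Step 19
Reactants: 26 methyl (1R,3aR,4R,5S,7aS)-3,5-diethyl-1,4,7-trimethyl-5-[(1E,3E)-4-phenylbuta-1,3-dien-1-yl]-3a,4,5,7a-tetrahydro-1H-indene-4-carboxylate
Product: 27 (1R,3aR,4R,5S,7aS)-3,5-diethyl-1,4,7-trimethyl-5-[(1E,3E)-4-phenylbuta-1,3-dien-1-yl]-3a,4,5,7a-tetrahydro-1H-indene-4-carboxylic acid (target)
Conditions: NaSEt, DMF, 80 °C; then cold 1 M HCl to pH 3–4
Reagents that add atoms: none
Why: The thiolate cleaves the ester by SN2 attack at the O-methyl carbon, which does not depend on the extreme hindrance at the acyl carbon and leaves the diene and all stereocentres untouched.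

**Compound list**
1 | (S)-4-[(tert-butyldimethylsilyl)oxy]cyclopent-2-en-1-one | O=C1C[C@H](O[Si](C)(C)C(C)(C)C)C=C1 | starting material
2 | (2S,3R,4S)-4-[(tert-butyldimethylsilyl)oxy]-2-methyl-3-(prop-1-en-2-yl)cyclopentan-1-one | O=C1C[C@H](O[Si](C)(C)C(C)(C)C)[C@@H](C(C)=C)[C@@H]1C | intermediate
3 | (4R,5S)-5-methyl-4-(prop-1-en-2-yl)cyclopent-2-en-1-one (trans) | O=C1C=C[C@@H](C(C)=C)[C@@H]1C | intermediate
4 | (4S,5S)-2-iodo-5-methyl-4-(prop-1-en-2-yl)cyclopent-2-en-1-one | O=C1C(I)=C[C@@H](C(C)=C)[C@@H]1C | intermediate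
5 | (4R,5S)-2-ethyl-5-methyl-4-(prop-1-en-2-yl)cyclopent-2-en-1-one | O=C1C(CC)=C[C@@H](C(C)=C)[C@@H]1C | intermediate
6 | methyl propanoate | CCC(=O)OC | starting material
7 | (E)-1-methoxy-1-(trimethylsilyloxy)prop-1-ene | C/C=C(/O[Si](C)(C)C)OC | intermediate
8 | methyl (2RS)-2-[(1S,4S,5R)-2-ethyl-4-methyl-5-(prop-1-en-2-yl)-3-(trimethylsilyloxy)cyclopent-2-en-1-yl]propanoate | CCC1=C(O[Si](C)(C)C)[C@@H](C)[C@H](C(C)=C)[C@H]1C(C)C(=O)OC | intermediate
9 | methyl (2RS)-2-[(1S,4S,5R)-2-ethyl-4-methyl-5-(prop-1-en-2-yl)-3-(trifluoromethylsulfonyloxy)cyclopent-2-en-1-yl]propanoate | CCC1=C(OS(=O)(=O)C(F)(F)F)[C@@H](C)[C@H](C(C)=C)[C@H]1C(C)C(=O)OC | intermediate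
10 | methyl (2RS)-2-[(1S,4R,5S)-2-ethyl-4-methyl-5-(prop-1-en-2-yl)cyclopent-2-en-1-yl]propanoate | CCC1=C[C@@H](C)[C@H](C(C)=C)[C@H]1C(C)C(=O)OC | intermediate
11 | (E)-2-ethylbut-2-enoic acid | C/C=C(\CC)C(=O)O | starting material
12 | (R)-2-[(benzyloxy)methyl]-2-ethylbut-3-enoic acid | OC(=O)[C@@](CC)(COCc1ccccc1)C=C | intermediate
13 | (R)-2-ethyl-2-(hydroxymethyl)but-3-enoic acid | OC(=O)[C@@](CC)(CO)C=C | intermediate
14 | 4-bromobenzoyl chloride | O=C(Cl)c1ccc(Br)cc1 | starting material
15 | (R)-2-{[(4-bromobenzoyl)oxy]methyl}-2-ethylbut-3-enoic acid | OC(=O)[C@@](CC)(COC(=O)c1ccc(Br)cc1)C=C | intermediate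
16 | (R)-2-(chlorocarbonyl)-2-ethylbut-3-en-1-yl 4-bromobenzoate | O=C(Cl)[C@@](CC)(COC(=O)c1ccc(Br)cc1)C=C | intermediate
17 | (R)-2-ethyl-2-formylbut-3-en-1-yl 4-bromobenzoate | O=C[C@@](CC)(COC(=O)c1ccc(Br)cc1)C=C | intermediate
18 | trimethylsilyl ketene acetal of 10 (E/Z mixture; ring 1R,4R,5S) | CCC1=C[C@@H](C)[C@H](C(C)=C)[C@H]1C(C)=C(OC)O[Si](C)(C)C | intermediate
19 | methyl (2R,3RS,4R)-4-{[(4-bromobenzoyl)oxy]methyl}-4-ethyl-2-[(1R,4R,5S)-2-ethyl-4-methyl-5-(prop-1-en-2-yl)cyclopent-2-en-1-yl]-3-hydroxy-2-methylhex-5-enoate | CCC1=C[C@@H](C)[C@H](C(C)=C)[C@H]1[C@@](C)(C(=O)OC)C(O)[C@@](CC)(COC(=O)c2ccc(Br)cc2)C=C | intermediate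
20 | methyl (2R,4R)-4-{[(4-bromobenzoyl)oxy]methyl}-4-ethyl-2-[(1R,4R,5S)-2-ethyl-4-methyl-5-(prop-1-en-2-yl)cyclopent-2-en-1-yl]-2-methyl-3-oxohex-5-enoate | CCC1=C[C@@H](C)[C@H](C(C)=C)[C@H]1[C@@](C)(C(=O)OC)C(=O)[C@@](CC)(COC(=O)c2ccc(Br)cc2)C=C | intermediate
21 | methyl (1R,3aR,4R,6R,8aS)-6-{[(4-bromobenzoyl)oxy]methyl}-3,6-diethyl-1,4,8-trimethyl-5-oxo-1,3a,4,5,6,8a-hexahydroazulene-4-carboxylate (trans-fused; CO2Me and CH2O cis) | CCC1=C[C@@H](C)[C@@H]2C(C)=C[C@@](COC(=O)c3ccc(Br)cc3)(CC)C(=O)[C@](C)(C(=O)OC)[C@@H]12 | intermediate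
22 | methyl (1R,3aR,4R,5S,7aS)-5-{[(4-bromobenzoyl)oxy]methyl}-3,5-diethyl-1,4,7-trimethyl-3a,4,5,7a-tetrahydro-1H-indene-4-carboxylate | CCC1=C[C@@H](C)[C@@H]2C(C)=C[C@@](COC(=O)c3ccc(Br)cc3)(CC)[C@](C)(C(=O)OC)[C@@H]12 | intermediate
23 | methyl (1R,3aR,4R,5S,7aS)-3,5-diethyl-5-(hydroxymethyl)-1,4,7-trimethyl-3a,4,5,7a-tetrahydro-1H-indene-4-carboxylate | CCC1=C[C@@H](C)[C@@H]2C(C)=C[C@@](CO)(CC)[C@](C)(C(=O)OC)[C@@H]12 | intermediate
24 | methyl (1R,3aR,4R,5S,7aS)-3,5-diethyl-5-formyl-1,4,7-trimethyl-3a,4,5,7a-tetrahydro-1H-indene-4-carboxylate | CCC1=C[C@@H](C)[C@@H]2C(C)=C[C@@](C=O)(CC)[C@](C)(C(=O)OC)[C@@H]12 | intermediate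
25 | diethyl [(E)-3-phenylprop-2-en-1-yl]phosphonate | CCOP(=O)(C/C=C/c1ccccc1)OCC | starting material
26 | methyl (1R,3aR,4R,5S,7aS)-3,5-diethyl-1,4,7-trimethyl-5-[(1E,3E)-4-phenylbuta-1,3-dien-1-yl]-3a,4,5,7a-tetrahydro-1H-indene-4-carboxylate | CCC1=C[C@@H](C)[C@@H]2C(C)=C[C@@](/C=C/C=C/c3ccccc3)(CC)[C@](C)(C(=O)OC)[C@@H]12 | intermediate
27 | (1R,3aR,4R,5S,7aS)-3,5-diethyl-1,4,7-trimethyl-5-[(1E,3E)-4-phenylbuta-1,3-dien-1-yl]-3a,4,5,7a-tetrahydro-1H-indene-4-carboxylic acid | CCC1=C[C@@H](C)[C@@H]2C(C)=C[C@@](/C=C/C=C/c3ccccc3)(CC)[C@](C)(C(=O)O)[C@@H]12 | target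

**Step count**
Total: 19 steps. Longest linear sequence: 14 steps (1 → 3 → 4 → 5 → 8 → 9 → 10 → 19 → 20 → 21 → 22 → 23 → 24 → 26 → 27).

**Steps most likely to fail**

Step 15 (key step). What may go wrong: 21 does not crystallise, or the solid softens or packs loosely, so the radical pair is not confined; the acyl radical then recloses at the allyl terminus (1,3-acyl shift) or the C5 allyl radical turns over before coupling. The fallback replaces lattice control by a covalent bridge and works in solution. It sets out from 21: neutral transesterification with methanol and 1,3-dichlorotetrabutyldistannoxane (toluene, 90 °C) removes the bromobenzoate to give the hydroxy keto ester F1. Under the same conditions its hydroxymethyl group lactonises onto the cis C4 ester to give the bridged keto δ-lactone F2. In F2 the ketone is the one-atom bridge of a bicyclo[4.3.1] system, so photolysis in degassed benzene (λ > 300 nm) should expel CO and join the two bridgeheads on the face fixed by the lactone, giving the cis-fused γ-lactone F3. KOH in aqueous dioxane opens F3 to the potassium hydroxy carboxylate F4, and MeI in DMF alkylates the carboxylate to give 23, where the route is rejoined before step 17.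

Step 12. What may go wrong: poor facial discrimination in the attack on C4 (rotamer control by allylic strain too weak, or reaction through the minor rotamer), or no addition between two carbons that are both flanked by fully substituted centres. The fallback introduces the methyl group last, so that the stereo-determining event is approach of a small electrophile to a planar, chelated β-keto ester enolate with the bulky acyl group in its plane. It sets out from 5: Mukaiyama–Michael addition of commercial 1-(tert-butyldimethylsilyloxy)-1-methoxyethene gives the acetate adduct F5 (TBS enol ether). CsF/PhNTf2 gives the enol triflate F6, and Pd/formate reduction gives the ester F7, as in steps 6 and 7. The lithium enolate of F7 (2 equiv LDA) is C-acylated with acid chloride 16 (taken from step 11 before the reduction) to give the β-keto ester F8. C-Methylation of its potassium enolate (K2CO3, MeI, acetone) gives 20, where the route is rejoined before step 14.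

Step 14. What may go wrong: the ruthenium carbene does not form on the neopentylic vinyl group or cannot reach the 1,1-disubstituted alkene, so that nothing happens or intermolecular metathesis takes over. The fallback closes the ring before the ketone is made, from a diene linked through an sp3 carbinol carbon that folds differently. It sets out from 19: ring-closing metathesis of the β-hydroxy ester gives the cycloheptenol F9, and Dess–Martin oxidation of F9 gives 21, where the route is rejoined before step 15.

**Further compounds**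
F1 | step 15 | methyl (1R,3aR,4R,6R,8aS)-3,6-diethyl-6-(hydroxymethyl)-1,4,8-trimethyl-5-oxo-1,3a,4,5,6,8a-hexahydroazulene-4-carboxylate | CCC1=C[C@@H](C)[C@@H]2C(C)=C[C@@](CO)(CC)C(=O)[C@](C)(C(=O)OC)[C@@H]12
F2 | step 15 | bridged keto δ-lactone of F1 (C4 carboxyl esterified by the C5 hydroxymethyl oxygen across the ketone) | CCC1=C[C@@H](C)[C@@H]2C(C)=C[C@@]3(CC)C(=O)[C@](C)(C(=O)OC3)[C@@H]12
F3 | step 15 | cis-fused γ-lactone of the hydroxy acid of 23 (C4 carboxyl esterified by the C5 hydroxymethyl oxygen) | CCC1=C[C@@H](C)[C@@H]2C(C)=C[C@@]3(CC)[C@](C)(C(=O)OC3)[C@@H]12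
F4 | step 15 | potassium (1R,3aR,4R,5S,7aS)-3,5-diethyl-5-(hydroxymethyl)-1,4,7-trimethyl-3a,4,5,7a-tetrahydro-1H-indene-4-carboxylate | CCC1=C[C@@H](C)[C@@H]2C(C)=C[C@@](CO)(CC)[C@](C)(C(=O)[O-])[C@@H]12.[K+]
F5 | step 12 | methyl 2-[(1R,4S,5R)-3-[(tert-butyldimethylsilyl)oxy]-2-ethyl-4-methyl-5-(prop-1-en-2-yl)cyclopent-2-en-1-yl]acetate | CCC1=C(O[Si](C)(C)C(C)(C)C)[C@@H](C)[C@H](C(C)=C)[C@H]1CC(=O)OC
F6 | step 12 | methyl 2-[(1R,4S,5R)-2-ethyl-4-methyl-5-(prop-1-en-2-yl)-3-(trifluoromethylsulfonyloxy)cyclopent-2-en-1-yl]acetate | CCC1=C(OS(=O)(=O)C(F)(F)F)[C@@H](C)[C@H](C(C)=C)[C@H]1CC(=O)OC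
F7 | step 12 | methyl 2-[(1R,4R,5S)-2-ethyl-4-methyl-5-(prop-1-en-2-yl)cyclopent-2-en-1-yl]acetate | CCC1=C[C@@H](C)[C@H](C(C)=C)[C@H]1CC(=O)OC
F8 | step 12 | methyl (2RS,4R)-4-{[(4-bromobenzoyl)oxy]methyl}-4-ethyl-2-[(1S,4R,5S)-2-ethyl-4-methyl-5-(prop-1-en-2-yl)cyclopent-2-en-1-yl]-3-oxohex-5-enoate | CCC1=C[C@@H](C)[C@H](C(C)=C)[C@H]1C(C(=O)OC)C(=O)[C@@](CC)(COC(=O)c2ccc(Br)cc2)C=C
F9 | step 14 | methyl (1R,3aR,4R,5RS,6R,8aS)-6-{[(4-bromobenzoyl)oxy]methyl}-3,6-diethyl-5-hydroxy-1,4,8-trimethyl-1,3a,4,5,6,8a-hexahydroazulene-4-carboxylate | CCC1=C[C@@H](C)[C@@H]2C(C)=C[C@@](COC(=O)c3ccc(Br)cc3)(CC)C(O)[C@](C)(C(=O)OC)[C@@H]12
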